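Start from 48.9%: the electrophile left in Wednesday's flask after 3.00 h, where its fast fall ends.

| flask | electrophile | nucleophile | remark | time |
|---|---|---|---|---|
| Sunday's | 0.30 M | 0.54 equiv | run made earlier |  |
| Wednesday's | 0.30 M | 1 equiv | run made earlier |  |
| oak | 0.30 M | 0.900 equiv |  | 20 h |
| cedar | 0.30 M | 1.40 equiv |  | 20 h |

| run | time / h | electrophile / % | target / % |
|---|---|---|---|
| Sunday's | 2.00 | 72.9 | 25.0 |
| Sunday's | 5.00 | 69.5 | 27.2 |
| Sunday's | 10.0 | 67.0 | 26.4 |
| Sunday's | 15.0 | 65.7 | 24.3 |
| Sunday's | 20.0 | 63.6 | 23.2 |
| Wednesday's | 1.50 | 56.5 | 42.2 |
| Wednesday's | 3.00 | 48.9 | 46.8 |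
| Wednesday's | 6.00 | 47.6 | 47.0 |
| Wednesday's | 10.0 | 45.5 | 45.6 |
| Wednesday's | 20.0 | 41.2 | 41.5 |

(readings scatter by 0.5 percentage points)

- part of the electrophile that has reacted at the end, oak
- part of the electrophile that has reacted at the end, cedar
- what raising the equivalents of nucleophile from its lowest to its highest value here does to the part of the electrophile that has reacted (changes below 5 percentage points count as none) (it falls / no change / it rises)

Read the electrophile column of Wednesday's run downward. It loses 7.6 percentage points between 1.50 h and 3.00 h, then 7.7 points more by 20.0 h. Now set the target column beside it: from 6.00 h on, target falls with the electrophile, from 47.0% to 41.5%, so the two seem to consume each other slowly.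

Next read across the runs. Define the nucleophile cost n, the equivalents charged divided by the fraction of electrophile gone when the fast fall ends. Wednesday's run gives n = 1.96, and Sunday's, from a different charge, gives 1.99 at 2.00 h. Read this as about two nucleophile per electrophile, with the nucleophile as the limiting reagent of the fast part.

Divide each new charge by n to estimate the size b of that fast part: 46.0% for oak, 71.5% for cedar. Add Wednesday's slow loss unchanged. My reckoning gives 53.7% for oak and 79.2% for cedar.

The forecast, which integrates the slow step instead, says 55% for oak, 78% for cedar, and it rises. Its ground: “a fast burst stalls at about half the nucleophile charged”.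

The flasks give 54.0% for oak and 74.4% for cedar; with more nucleophile, it rises, by 20 points.

    electrophile + nucleophile ⇌ acid set free + target (K = 1.00, k = 2.99 /M/h)
    nucleophile + acid set free ⇌ protonated nucleophile, settled at all times (K = 340 /M)
    electrophile + target → side product (k = 0.0693 /M/h)

Cedar's lead comes from its equivalents of nucleophile: at oak's equivalents the answer is 54.0%. Test b on the end states. Side product counts two, one of them consumed target, so target plus side product over two returns the net turnover of the first step up to that time. Oak returns 45.6% against its estimated 46.0%, while cedar returns 66.7% against its estimated 71.5%. A neighbour flask like oak but with 0.12 M of electrophile reaches 49.5% reacted and returns 45.8% of its own charge, against the same estimated 46.0%.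

The data stem from a simulated flask with made-up constants, and the scatter is random.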